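The pyranone C ring (O1–C2–C3–C4–C4a–C8a) is cut at C2–C3 and O1–C8a. The C=O of a B-ring aldehyde is thereby inserted as the C2–O1 unit between C3 and C8a of an A-ring ketone. The step uses the C4 carbonyl twice: as the enolate anchor for C3 and as the ortho activator of C8a for SNAr. Its precursors are a dienyl benzaldehyde and the silyl enol ether of a 2-fluoroaryl α-MOM-oxy ketone. Under a chiral ammonium fluoride, reversible aldolates are funnelled through fluoride-releasing ring closure into the trans-(2R,3R)-flavanonol. An exo-selective chiral borate Diels–Alder reaction with a 2'-hydroxychalcone then builds the cyclohexene.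

Key step: step 9

Assumption: the sense of induction of the chiral catalyst in step 9 is assigned provisionally. The (R,R)-ammonium salt is equally available and would be used if the opposite sense is found. For step 12 both enantiomers of VANOL are equally available, and whichever gives the configuration drawn is meant.

Step 1
Reactants: 1 2,4-dihydroxybenzaldehyde
Product: 2 2,4-bis(methoxymethoxy)benzaldehyde
Conditions: NaH, MOMCl, DMF, 0 °C → rt
Reagents that add atoms: chloromethyl methyl ether (MOMCl), COCCl
Why: Williamson-type O-alkylation of both phenoxides gives base-stable acetal ethers that later also direct the lithiation, and no stereocentre is formed.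

Step 2
Reactants: 2 2,4-bis(methoxymethoxy)benzaldehyde
Product: 5 3-iodo-2,4-bis(methoxymethoxy)benzaldehyde, via lithium amino alkoxide 3 (not isolated), via C3-lithiated amino alkoxide 4 (not isolated)
Conditions: 1-methylpiperazine, n-BuLi, THF, −20 °C; then 2; n-BuLi, −20 → 0 °C; I2, −78 °C → rt; aq NH4Cl
Reagents that add atoms: iodine, II
Why: Directed ortho-metalation on an aldehyde masked in situ, in which the lithium amide adds to the CHO group to give a weakly directing α-amino alkoxide, the two MOM ethers jointly direct n-BuLi to C3 between them, iodine traps the aryllithium and work-up returns the aldehyde.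

Step 3
Reactants: 6 2-methylbut-1-en-3-yne
Product: 7 (E)-4,4,5,5-tetramethyl-2-(3-methylbuta-1,3-dien-1-yl)-1,3,2-dioxaborolane
Conditions: HBpin, Cp2ZrHCl (5 mol %), CH2Cl2, 0 °C → rt
Reagents that add atoms: pinacolborane, [H]B1OC(C)(C)C(C)(C)O1
Why: Zirconocene-catalysed syn-hydroboration of the terminal alkyne places boron at the terminus and fixes the E geometry, while the 1,1-disubstituted alkene is left untouched.

Step 4
Reactants: 5 3-iodo-2,4-bis(methoxymethoxy)benzaldehyde; 7 (E)-4,4,5,5-tetramethyl-2-(3-methylbuta-1,3-dien-1-yl)-1,3,2-dioxaborolane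
Product: 8 2,4-bis(methoxymethoxy)-3-[(1E)-3-methylbuta-1,3-dien-1-yl]benzaldehyde
Conditions: Pd(OAc)2 (5 mol %), SPhos (10 mol %), K3PO4, THF–H2O, 50 °C
Reagents that add atoms: none
Why: Suzuki–Miyaura coupling with a bulky biarylphosphine accepts the di-ortho-substituted iodide, tolerates the aldehyde and transfers the dienyl group with retention of the E geometry.

Step 5
Reactants: 9 1-(2-fluoro-4-hydroxyphenyl)ethan-1-one
Product: 10 2-bromo-1-(2-fluoro-4-hydroxyphenyl)ethan-1-one
Conditions: CuBr2 (2 equiv), EtOAc–CHCl3, reflux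
Reagents that add atoms: copper(II) bromide, [Cu+2].[Br-].[Br-]
Why: Heterogeneous α-bromination of an aryl methyl ketone with copper(II) bromide is selective for the side chain of hydroxyacetophenones, because the ring is deactivated by the acyl and fluoro groups.

Step 6
Reactants: 10 2-bromo-1-(2-fluoro-4-hydroxyphenyl)ethan-1-one
Product: 12 1-(2-fluoro-4-hydroxyphenyl)-2-hydroxyethan-1-one, via formate ester 11 (not isolated)
Conditions: HCO2Na, EtOH–H2O, reflux
Reagents that add atoms: sodium formate, [Na+].[O-]C=O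
Why: SN2 displacement of the phenacyl bromide by formate and hydrolysis of the labile formate ester in the same pot give the α-hydroxy ketone in a medium too weakly basic for SNAr at the C–F bond.

Step 7
Reactants: 12 1-(2-fluoro-4-hydroxyphenyl)-2-hydroxyethan-1-one
Product: 13 1-[2-fluoro-4-(methoxymethoxy)phenyl]-2-(methoxymethoxy)ethan-1-one
Conditions: MOMCl, iPr2NEt, CH2Cl2, 0 °C → rt
Reagents that add atoms: chloromethyl methyl ether (MOMCl), COCCl
Why: O-alkylation of the phenol and the primary alcohol under amine base avoids a free alkoxide that could displace the ortho fluoride, and the side-chain MOM group later blocks five-membered ring closure.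

Step 8
Reactants: 13 1-[2-fluoro-4-(methoxymethoxy)phenyl]-2-(methoxymethoxy)ethan-1-one
Product: 15 (Z)-{1-[2-fluoro-4-(methoxymethoxy)phenyl]-2-(methoxymethoxy)ethenyl}oxy(trimethyl)silane, via chelated lithium enolate 14 (not isolated)
Conditions: LiHMDS, THF, −78 °C; TMSCl, −78 → 0 °C; pentane, filtration
Reagents that add atoms: chlorotrimethylsilane, C[Si](C)(C)Cl
Why: Kinetic deprotonation gives the lithium-chelated Z-enolate (enolate oxygen and MOM oxygen cis), which is O-silylated to the Z-silyl enol ether.

Step 9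
Reactants: 8 2,4-bis(methoxymethoxy)-3-[(1E)-3-methylbuta-1,3-dien-1-yl]benzaldehyde; 15 (Z)-{1-[2-fluoro-4-(methoxymethoxy)phenyl]-2-(methoxymethoxy)ethenyl}oxy(trimethyl)silane
Product: 17 (2R,3R)-2-{2,4-bis(methoxymethoxy)-3-[(1E)-3-methylbuta-1,3-dien-1-yl]phenyl}-3,7-bis(methoxymethoxy)chroman-4-one, via anti aldolate 16 (not isolated)
Conditions: (S,S)-3,4,5-trifluorophenyl-NAS bromide (10 mol %), CsF (10 mol %, pre-stirred), 15 (1.3 equiv), 4 Å MS, toluene–THF, −20 °C → rt
Reagents that add atoms: none
Why: Proposed new method: the ammonium fluoride desilylates 15 to a chiral ammonium enolate that adds reversibly through C3 to the aldehyde carbon of 8 (C2–C3 bond), the benzylic alkoxide O1 of 16 then attacks C8a, which the ortho C4 carbonyl turns into a vinylogous acyl fluoride carbon, and the expelled fluoride (O1–C8a bond) returns to the cation and desilylates the next molecule of 15, so the chain runs without a stoichiometric base that could open the product by E1cB. The closest known reaction types are the chiral ammonium fluoride-catalysed Mukaiyama-type aldol addition, the fluoride-catalysed SNAr of silyl ethers with aryl fluorides and the phase-transfer-catalysed asymmetric Darzens condensation, in which equilibrating aldolates are likewise resolved by a chiral cation in an irreversible ring-closing displacement. The one new ring, the pyranone C ring, closes by intramolecular SNAr, formally a 6-endo-trig addition to C8a=C4a–C4=O via a Meisenheimer enolate followed by loss of fluoride. C3 is controlled relative to C2 by the half-chair closing transition state, which places the aryl and OMOM groups both pseudo-equatorial so that the anti aldolate closes fast while the syn aldolate reverts by retro-aldol, and C2 is controlled by the C2-symmetric cation that is ion-paired with the alkoxide and the developing Meisenheimer anion in this selectivity-determining closure. The step needs six- over five-membered closure, attack at the aldehyde only and an intact diene: the MOM group on the C3 oxygen removes the competing alkoxide that would give a benzofuranone, 8 has no other electrophilic carbonyl or acidic proton, and the MOM ethers and the diene are inert to fluoride and enolate. The C7 OMOM donor is meta to C8a and so does not deactivate the attacked carbon, and the irreversible closure drains the unfavourable aldol equilibrium of the electron-rich aldehyde.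

Step 10
Reactants: 18 1-(2,4-dihydroxyphenyl)ethan-1-one
Product: 19 1-[2-hydroxy-4-(methoxymethoxy)phenyl]ethan-1-one
Conditions: MOMCl (1.1 equiv), K2CO3, acetone, rt
Reagents that add atoms: chloromethyl methyl ether (MOMCl), COCCl
Why: Selective O-alkylation occurs at the 4-OH because the 2-OH is hydrogen-bonded to the ketone and far less nucleophilic under carbonate base.

Step 11
Reactants: 19 1-[2-hydroxy-4-(methoxymethoxy)phenyl]ethan-1-one; 2 2,4-bis(methoxymethoxy)benzaldehyde
Product: 20 (E)-3-[2,4-bis(methoxymethoxy)phenyl]-1-[2-hydroxy-4-(methoxymethoxy)phenyl]prop-2-en-1-one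
Conditions: KOH, EtOH, rt; aq citric acid work-up
Reagents that add atoms: none
Why: Claisen–Schmidt condensation (aldol addition and E1cB dehydration) gives the thermodynamically favoured E-chalcone and leaves the chelated 2'-OH free for boron binding.

Step 12
Reactants: 17 (2R,3R)-2-{2,4-bis(methoxymethoxy)-3-[(1E)-3-methylbuta-1,3-dien-1-yl]phenyl}-3,7-bis(methoxymethoxy)chroman-4-one; 20 (E)-3-[2,4-bis(methoxymethoxy)phenyl]-1-[2-hydroxy-4-(methoxymethoxy)phenyl]prop-2-en-1-one
Product: 21 (2R,3R)-2-{3-[(1R,5S,6R)-5-[2,4-bis(methoxymethoxy)phenyl]-6-[2-hydroxy-4-(methoxymethoxy)benzoyl]-3-methylcyclohex-2-en-1-yl]-2,4-bis(methoxymethoxy)phenyl}-3,7-bis(methoxymethoxy)chroman-4-one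
Conditions: VANOL (30 mol %, enantiomer chosen for the configuration of 21), B(OPh)3 (25 mol %), 4 Å MS, PhCF3, 40 °C
Reagents that add atoms: none
Why: Chiral borate-catalysed Diels–Alder reaction of a 2'-hydroxychalcone, in which the phenol and ketone of 20 bind boron and lower the LUMO, the 1-aryl and 3-methyl groups of the diene reinforce one regiochemistry, the E-alkene fixes the C5/C6 trans relation, the exo approach that this catalyst class can favour for a di-ortho-substituted aryl diene sets C1/C6 trans, and the vaulted ligand shields one enone face to set the absolute configuration (1R,5S,6R).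

Step 13
Reactants: 21 (2R,3R)-2-{3-[(1R,5S,6R)-5-[2,4-bis(methoxymethoxy)phenyl]-6-[2-hydroxy-4-(methoxymethoxy)benzoyl]-3-methylcyclohex-2-en-1-yl]-2,4-bis(methoxymethoxy)phenyl}-3,7-bis(methoxymethoxy)chroman-4-one
Product: 22 guangsangon K
Conditions: HCl (1.25 M in MeOH), MeOH–THF, 35 °C
Reagents that add atoms: none
Why: Acid-catalysed acetal exchange with methanol removes all seven MOM groups under the mild conditions used for prenylated polyphenols, which spare a trisubstituted alkene next to free phenols, and no stereocentre is touched.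

Compound list
1 | 2,4-dihydroxybenzaldehyde | O=Cc1ccc(O)cc1O | starting material
2 | 2,4-bis(methoxymethoxy)benzaldehyde | COCOc1ccc(C=O)c(OCOC)c1 | intermediate
3 | lithium [2,4-bis(methoxymethoxy)phenyl](4-methylpiperazin-1-yl)methanolate (masked aldehyde) | COCOc1ccc(C([O-])N2CCN(C)CC2)c(OCOC)c1.[Li+] | intermediate
4 | 3-lithio derivative of 3 (aryllithium between the two MOM ethers) | [Li]c1c(OCOC)ccc(C([O-])N2CCN(C)CC2)c1OCOC.[Li+] | intermediate
5 | 3-iodo-2,4-bis(methoxymethoxy)benzaldehyde | COCOc1ccc(C=O)c(OCOC)c1I | intermediate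
6 | 2-methylbut-1-en-3-yne | C=C(C)C#C | starting material
7 | (E)-4,4,5,5-tetramethyl-2-(3-methylbuta-1,3-dien-1-yl)-1,3,2-dioxaborolane | C=C(C)/C=C/B1OC(C)(C)C(C)(C)O1 | intermediate
8 | 2,4-bis(methoxymethoxy)-3-[(1E)-3-methylbuta-1,3-dien-1-yl]benzaldehyde | C=C(C)/C=C/c1c(OCOC)ccc(C=O)c1OCOC | intermediate
9 | 1-(2-fluoro-4-hydroxyphenyl)ethan-1-one | CC(=O)c1ccc(O)cc1F | starting material
10 | 2-bromo-1-(2-fluoro-4-hydroxyphenyl)ethan-1-one | O=C(CBr)c1ccc(O)cc1F | intermediate
11 | 2-(2-fluoro-4-hydroxyphenyl)-2-oxoethyl formate | O=COCC(=O)c1ccc(O)cc1F | intermediate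
12 | 1-(2-fluoro-4-hydroxyphenyl)-2-hydroxyethan-1-one | O=C(CO)c1ccc(O)cc1F | intermediate
13 | 1-[2-fluoro-4-(methoxymethoxy)phenyl]-2-(methoxymethoxy)ethan-1-one | COCOCC(=O)c1ccc(OCOC)cc1F | intermediate
14 | lithium (Z)-1-[2-fluoro-4-(methoxymethoxy)phenyl]-2-(methoxymethoxy)ethen-1-olate | COCO/C=C(\[O-])c1ccc(OCOC)cc1F.[Li+] | intermediate
15 | (Z)-{1-[2-fluoro-4-(methoxymethoxy)phenyl]-2-(methoxymethoxy)ethenyl}oxy(trimethyl)silane | COCO/C=C(\O[Si](C)(C)C)c1ccc(OCOC)cc1F | intermediate
16 | (1R,2R)-1-{2,4-bis(methoxymethoxy)-3-[(1E)-3-methylbuta-1,3-dien-1-yl]phenyl}-3-[2-fluoro-4-(methoxymethoxy)phenyl]-2-(methoxymethoxy)-3-oxopropan-1-olate (anti aldolate, chiral ammonium salt, anion drawn) | C=C(C)/C=C/c1c(OCOC)ccc([C@@H]([O-])[C@@H](OCOC)C(=O)c2ccc(OCOC)cc2F)c1OCOC | intermediate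
17 | (2R,3R)-2-{2,4-bis(methoxymethoxy)-3-[(1E)-3-methylbuta-1,3-dien-1-yl]phenyl}-3,7-bis(methoxymethoxy)chroman-4-one | C=C(C)/C=C/c1c(OCOC)ccc([C@H]2Oc3cc(OCOC)ccc3C(=O)[C@@H]2OCOC)c1OCOC | intermediate
18 | 1-(2,4-dihydroxyphenyl)ethan-1-one | CC(=O)c1ccc(O)cc1O | starting material
19 | 1-[2-hydroxy-4-(methoxymethoxy)phenyl]ethan-1-one | CC(=O)c1ccc(OCOC)cc1O | intermediate
20 | (E)-3-[2,4-bis(methoxymethoxy)phenyl]-1-[2-hydroxy-4-(methoxymethoxy)phenyl]prop-2-en-1-one | O=C(/C=C/c1ccc(OCOC)cc1OCOC)c1ccc(OCOC)cc1O | intermediate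
21 | (2R,3R)-2-{3-[(1R,5S,6R)-5-[2,4-bis(methoxymethoxy)phenyl]-6-[2-hydroxy-4-(methoxymethoxy)benzoyl]-3-methylcyclohex-2-en-1-yl]-2,4-bis(methoxymethoxy)phenyl}-3,7-bis(methoxymethoxy)chroman-4-one | CC1=C[C@@H](c2c(OCOC)ccc([C@H]3Oc4cc(OCOC)ccc4C(=O)[C@@H]3OCOC)c2OCOC)[C@H](C(=O)c2ccc(OCOC)cc2O)[C@@H](c2ccc(OCOC)cc2OCOC)C1 | intermediate
22 | guangsangon K, (2R,3R)-2-{3-[(1R,5S,6R)-6-(2,4-dihydroxybenzoyl)-5-(2,4-dihydroxyphenyl)-3-methylcyclohex-2-en-1-yl]-2,4-dihydroxyphenyl}-3,7-dihydroxychroman-4-one | CC1=C[C@@H](c2c(O)ccc([C@H]3Oc4cc(O)ccc4C(=O)[C@@H]3O)c2O)[C@H](C(=O)c2ccc(O)cc2O)[C@@H](c2ccc(O)cc2O)C1 | target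

Total step count: 13.
Longest linear sequence: 7 steps (steps 5, 6, 7, 8, 9, 12, 13; 9 → 10 → 12 → 13 → 15 → 17 → 21 → 22).

Steps most likely to fail

1. Step 9. Ring closure may be slow, which would allow elimination of silyloxide from the silylated aldol to an enone. An achiral-cation background pathway may erode the enantio-discrimination. Residual base may open the product ring. The fallback uses known chemistry only, sets out from 8 and 19 and comes back at 17.
   - Claisen–Schmidt condensation of 8 with 19 (KOH, EtOH) should give the (E)-2'-hydroxychalcone F1.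
   - Silylation of the chelated phenol (TBSOTf, 2,6-lutidine) should give the 2'-O-TBS chalcone F2.
   - Juliá–Colonna epoxidation (poly-L-leucine, urea–H2O2, DBU, THF) attacks only the enone and not the diene, and should give the (αR,βS)-epoxy ketone F3.
   - TBAF frees the phenoxide, which opens the epoxide at the benzylic carbon with inversion, as in the closure of the Algar–Flynn–Oyamada reaction. This should give the trans-(2R,3R)-3-hydroxyflavanone F4.
   - MOMCl/iPr2NEt then gives 17.

2. Step 12. Exo/endo and facial selectivity may be poor, or the α-alkoxy ketone of the C ring may sequester the borate. The fallback inverts the order of the two fragment unions, sets out from 8 and 20 and comes back at 22.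
   - The same borate-catalysed cycloaddition is run on the small achiral diene 8. No C-ring ketone competes for boron there, and the exo adduct can be enriched by crystallisation. This should give the cyclohexenyl benzaldehyde F5.
   - MOMCl/iPr2NEt caps the chelated phenol to give the hexa-MOM aldehyde F6.
   - Annulation with 15 under the conditions of step 9 gives the octa-MOM ether F7. Any minor C2/C3 isomer is then a separable diastereomer.
   - The conditions of step 13 give 22.

3. Step 13. Before the last acetal is cleaved, acid may add a liberated ortho-phenol to the ring alkene, cause ketalisation of the aroyl ketone, or epimerise C2. The fallback replaces direct acid solvolysis by a protecting-group exchange, sets out from 21 and comes back at 22.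
   - TESOTf/2,2'-bipyridyl (CH2Cl2, 0 °C, then water) should convert the six aryl MOM ethers into aryl triethylsilyl ethers without Brønsted acid.
   - The same treatment should release the C3 hydroxyl via its bipyridinium acetal, giving the hexakis(triethylsilyl) ether F8.
   - Buffered fluoride (TBAF–AcOH, THF, 0 °C) then frees the phenols near neutral pH.

Further compounds
F1 | step 9 | (E)-3-{2,4-bis(methoxymethoxy)-3-[(1E)-3-methylbuta-1,3-dien-1-yl]phenyl}-1-[2-hydroxy-4-(methoxymethoxy)phenyl]prop-2-en-1-one | COCOc1ccc(C(=O)/C=C/c2ccc(OCOC)c(/C=C/C(C)=C)c2OCOC)c(O)c1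
F2 | step 9 | 2'-O-tert-butyldimethylsilyl ether of F1 | COCOc1ccc(C(=O)/C=C/c2ccc(OCOC)c(/C=C/C(C)=C)c2OCOC)c(O[Si](C)(C)C(C)(C)C)c1
F3 | step 9 | [(2R,3S)-3-{2,4-bis(methoxymethoxy)-3-[(1E)-3-methylbuta-1,3-dien-1-yl]phenyl}oxiran-2-yl][2-(tert-butyldimethylsilyloxy)-4-(methoxymethoxy)phenyl]methanone | COCOc1ccc(C(=O)[C@@H]2O[C@H]2c3ccc(OCOC)c(/C=C/C(C)=C)c3OCOC)c(O[Si](C)(C)C(C)(C)C)c1
F4 | step 9 | (2R,3R)-2-{2,4-bis(methoxymethoxy)-3-[(1E)-3-methylbuta-1,3-dien-1-yl]phenyl}-3-hydroxy-7-(methoxymethoxy)chroman-4-one | C=C(C)/C=C/c1c(OCOC)ccc([C@H]2Oc3cc(OCOC)ccc3C(=O)[C@@H]2O)c1OCOC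
F5 | step 12 | 3-[(1R,5S,6R)-5-[2,4-bis(methoxymethoxy)phenyl]-6-[2-hydroxy-4-(methoxymethoxy)benzoyl]-3-methylcyclohex-2-en-1-yl]-2,4-bis(methoxymethoxy)benzaldehyde | CC1=C[C@@H](c2c(OCOC)ccc(C=O)c2OCOC)[C@H](C(=O)c2ccc(OCOC)cc2O)[C@@H](c2ccc(OCOC)cc2OCOC)C1
F6 | step 12 | 3-[(1R,5S,6R)-6-[2,4-bis(methoxymethoxy)benzoyl]-5-[2,4-bis(methoxymethoxy)phenyl]-3-methylcyclohex-2-en-1-yl]-2,4-bis(methoxymethoxy)benzaldehyde | CC1=C[C@@H](c2c(OCOC)ccc(C=O)c2OCOC)[C@H](C(=O)c2ccc(OCOC)cc2OCOC)[C@@H](c2ccc(OCOC)cc2OCOC)C1
F7 | step 12 | octa-MOM ether of guangsangon K (21 with the chelated phenol also as its MOM ether) | CC1=C[C@@H](c2c(OCOC)ccc([C@H]3Oc4cc(OCOC)ccc4C(=O)[C@@H]3OCOC)c2OCOC)[C@H](C(=O)c2ccc(OCOC)cc2OCOC)[C@@H](c2ccc(OCOC)cc2OCOC)C1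
F8 | step 13 | hexakis(triethylsilyl) aryl ether of guangsangon K (C3 hydroxyl and chelated phenol free) | CC1=C[C@@H](c2c(O[Si](CC)(CC)CC)ccc([C@H]3Oc4cc(O[Si](CC)(CC)CC)ccc4C(=O)[C@@H]3O)c2O[Si](CC)(CC)CC)[C@H](C(=O)c2ccc(O[Si](CC)(CC)CC)cc2O)[C@@H](c2ccc(O[Si](CC)(CC)CC)cc2O[Si](CC)(CC)CC)C1
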